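**Strategy.** The route hinges on cutting the tetrasubstituted C8=C9 alkene of ring B (labdane numbering), which lies between quaternary C10 and C7 and carries no stereochemistry. Ring-closing metathesis of a 1,1-disubstituted alkene on C10 with a second one at the end of the C5 chain forms C8=C9 and ring B in one operation. It exploits the fact that both arms already sit on the adjacent ring A atoms C10 and C5. The precursor is a (2R,3S)-2,3-disubstituted cyclohexanone (C4 ketone), assembled by copper-catalysed asymmetric alkenyl conjugate addition (C10) and alkylation of the derived enolate (C5). C4 is set last by reductive methylation of an enoate.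

Key step: step 8

Remark: labdane numbering is used for all atoms (C4 ketone/ester carbon, C5 ring-fusion CH, C10 quaternary carbon with the angular methyl, C8=C9 ring B alkene, C11–C15 side chain). TBSO = tert-butyl(dimethyl)silyloxy. The chiral ligand of step 5 is assumed to be available in the antipode that gives (S)-C10.

Step 1
Reactants: 1 geranyl acetate [(2E)-3,7-dimethylocta-2,6-dien-1-yl acetate]
Product: 2 (2E)-5-(3,3-dimethyloxiran-2-yl)-3-methylpent-2-en-1-yl acetate (racemic at the epoxide carbon)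
Conditions: mCPBA (1.05 equiv), CH2Cl2, -20 to 0 °C
Reagents that add atoms: 3-chloroperoxybenzoic acid (mCPBA), O=C(OO)c1cccc(Cl)c1
Why: Prilezhaev epoxidation should pick the electron-rich 6,7-alkene because the 2,3-alkene is deactivated by the allylic acetoxy group; the epoxide stereocentre is racemic and is destroyed in step 2.

Step 2
Reactants: 2 (2E)-5-(3,3-dimethyloxiran-2-yl)-3-methylpent-2-en-1-yl acetate
Product: 4 (2E)-3-methyl-6-oxohex-2-en-1-yl acetate, via 6,7-diol 3 (not isolated)
Conditions: H5IO6 (1.2 equiv), THF/H2O, 0 to 23 °C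
Reagents that add atoms: none
Why: Acid-promoted epoxide hydrolysis to diol 3 followed by periodate glycol cleavage (Malaprade reaction) should release acetone and the aldehyde without touching the allylic acetate or the remaining E alkene.

Step 3
Reactants: 4 (2E)-3-methyl-6-oxohex-2-en-1-yl acetate
Product: 6 (2E)-3-methylhept-2-en-6-yn-1-ol, via acetoxy enyne 5 (not isolated)
Conditions: dimethyl (1-diazo-2-oxopropyl)phosphonate (1.3 equiv), K2CO3 (3 equiv), MeOH, 0 to 23 °C, until the acetate is fully cleaved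
Reagents that add atoms: dimethyl (1-diazo-2-oxopropyl)phosphonate (Ohira–Bestmann reagent), CC(=O)C(=[N+]=[N-])P(=O)(OC)OC
Why: Seyferth–Gilbert homologation in its Ohira–Bestmann form converts the aldehyde into the terminal alkyne, and the same K2CO3/MeOH medium methanolyses the acetate, which could not survive the aluminium hydride of step 5.

Step 4
Reactants: 6 (2E)-3-methylhept-2-en-6-yn-1-ol
Product: 7 tert-butyl(dimethyl){[(2E)-3-methylhept-2-en-6-yn-1-yl]oxy}silane
Conditions: TBSCl (1.2 equiv), imidazole, DMF, 0 to 23 °C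
Reagents that add atoms: tert-butyl(chloro)dimethylsilane (TBSCl), CC(C)(C)[Si](C)(C)Cl
Why: Imidazole-promoted silylation of the primary allylic alcohol gives an ether that should be inert to the hydride, organolithium, enolate, metathesis and carbonylation conditions of steps 5 to 11.

Step 5
Reactants: 7 tert-butyl(dimethyl){[(2E)-3-methylhept-2-en-6-yn-1-yl]oxy}silane; 8 3-methylcyclohex-2-en-1-one
Product: 11 trimethyl({(3S)-3-methyl-3-[(5E)-7-(TBSO)-5-methylhepta-1,5-dien-2-yl]cyclohex-1-en-1-yl}oxy)silane, via alkenylaluminium 9 (not isolated), via aluminium enolate 10 (not isolated)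
Conditions: 7 (1.5 equiv), iBu2AlH (1.4 equiv), NiCl2[Ph2P(CH2)3PPh2] (3 mol%), THF, 0 to 23 °C; then 8 (1.0 equiv), copper thiophene-2-carboxylate (CuTC, 5 mol%), chiral SimplePhos-type aminophosphine (10 mol%), Et2O, -30 °C; then Me3SiOTf (2 equiv), -78 to 0 °C; Et3N, aq. NaHCO3 work-up
Reagents that add atoms: trimethylsilyl trifluoromethanesulfonate, C[Si](C)(C)OS(=O)(=O)C(F)(F)F
Why: Nickel-catalysed α-selective hydroalumination of the terminal alkyne gives the 1,1-disubstituted alkenylaluminium 9, copper-catalysed asymmetric conjugate addition to the β-methyl enone (ligand control, alkenyl delivered to the Si face of C3 of 8) sets quaternary C10 as S, and O-silylation of aluminium enolate 10 stores the C4–C5 enolate regiochemistry.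

Step 6
Reactants: 12 4-bromo-2-methylbut-1-ene
Product: 13 4-iodo-2-methylbut-1-ene
Conditions: NaI (2 equiv), acetone, reflux, dark
Reagents that add atoms: sodium iodide, [Na+].[I-]
Why: Finkelstein halide exchange (SN2, driven by precipitation of NaBr) provides the iodide, a much better partner than the bromide for a hindered enolate.

Step 7
Reactants: 11 trimethyl({(3S)-3-methyl-3-[(5E)-7-(TBSO)-5-methylhepta-1,5-dien-2-yl]cyclohex-1-en-1-yl}oxy)silane; 13 4-iodo-2-methylbut-1-ene
Product: 15 (2R,3S)-3-methyl-2-(3-methylbut-3-en-1-yl)-3-[(5E)-7-(TBSO)-5-methylhepta-1,5-dien-2-yl]cyclohexan-1-one, via lithium enolate 14 (not isolated)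
Conditions: MeLi (1.05 equiv), THF, 0 to 23 °C; then HMPA, 13 (3 equiv), -40 to 0 °C
Reagents that add atoms: none
Why: Regiospecific enolate alkylation from a silyl enol ether: MeLi cleaves the O–Si bond to give lithium enolate 14 at C4–C5 only, and SN2 attack on the primary iodide in THF/HMPA (iodide in excess to offset loss to E2) should occur at C5 anti to the bulkier alkenyl group on C10, so that the new chain ends up cis to the C10 methyl and C5 is set as R (trans isomer 15).

Step 8
Reactants: 15 (2R,3S)-3-methyl-2-(3-methylbut-3-en-1-yl)-3-[(5E)-7-(TBSO)-5-methylhepta-1,5-dien-2-yl]cyclohexan-1-one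
Product: 16 (4aS,8aR)-5-[(3E)-5-(TBSO)-3-methylpent-3-en-1-yl]-4a,6-dimethyl-3,4,4a,7,8,8a-hexahydronaphthalen-1(2H)-one
Conditions: RuCl2(=CH-C6H4-2-OiPr)[1,3-bis(2-methylphenyl)imidazolidin-2-ylidene] (10 mol% in two portions), C6H6 (0.005 M), 60 °C, argon sparge
Reagents that add atoms: none
Why: Olefin metathesis through ruthenacyclobutanes: the ruthenium carbene first exchanges onto the less hindered C8 methylidene at the end of the C5 chain, the new alkylidene adds across the neopentyl C9 methylidene on C10 in a [2+2] step, and cycloreversion releases the C8=C9 alkene and a ruthenium methylidene while ethene is swept out of solution. The closest known reaction type is ring-closing metathesis of two 1,1-disubstituted alkenes to tetrasubstituted cycloalkenes with ruthenium catalysts that carry small N-aryl carbene ligands, including closures beside quaternary carbons. Ring B closes as a six-membered carbocycle from a 1,7-diene whose two arms stand trans to each other on the adjacent ring A carbons C5 and C10. No stereocentre is formed, and C5 and C10 are not touched under these neutral conditions. The step needs the two 1,1-disubstituted alkenes to pair in preference to reaction at the C13=C14 alkene and to intermolecular coupling; the trisubstituted alkene is less reactive and could only close a four- or nine-membered ring, and high dilution favours cyclisation.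

Step 9
Reactants: 16 (4aS,8aR)-5-[(3E)-5-(TBSO)-3-methylpent-3-en-1-yl]-4a,6-dimethyl-3,4,4a,7,8,8a-hexahydronaphthalen-1(2H)-one
Product: 18 (4aS,8aR)-5-[(3E)-5-(TBSO)-3-methylpent-3-en-1-yl]-4a,6-dimethyl-3,4,4a,7,8,8a-hexahydronaphthalen-1-yl trifluoromethanesulfonate, via lithium enolate 17 (not isolated)
Conditions: LiN(iPr)2 (1.1 equiv), THF, -78 °C; then PhNTf2 (1.2 equiv), -78 to 0 °C
Reagents that add atoms: N-phenylbis(trifluoromethanesulfonimide), O=S(=O)(N(c1ccccc1)S(=O)(=O)C(F)(F)F)C(F)(F)F
Why: Kinetic deprotonation at -78 °C removes a C3 hydrogen and not the hindered tertiary C5 hydrogen, so O-sulfonylation of enolate 17 (kinetic enolate triflation) gives the C3=C4 enol triflate and leaves the C5 configuration untouched.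

Step 10
Reactants: 18 (4aS,8aR)-5-[(3E)-5-(TBSO)-3-methylpent-3-en-1-yl]-4a,6-dimethyl-3,4,4a,7,8,8a-hexahydronaphthalen-1-yl trifluoromethanesulfonate
Product: 19 methyl (4aS,8aR)-5-[(3E)-5-(TBSO)-3-methylpent-3-en-1-yl]-4a,6-dimethyl-3,4,4a,7,8,8a-hexahydronaphthalene-1-carboxylate
Conditions: Pd(OAc)2 (5 mol%), PPh3 (10 mol%), CO (1 atm), Et3N (2 equiv), MeOH/DMF, 50 °C
Reagents that add atoms: carbon monoxide, [C-]#[O+]; methanol, CO
Why: Palladium-catalysed methoxycarbonylation of an enol triflate (oxidative addition to zerovalent palladium, CO insertion, methanolysis of the acylpalladium) installs the C4 carboxyl carbon under conditions harmless to the silyl ether and the alkenes.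

Step 11
Reactants: 19 methyl (4aS,8aR)-5-[(3E)-5-(TBSO)-3-methylpent-3-en-1-yl]-4a,6-dimethyl-3,4,4a,7,8,8a-hexahydronaphthalene-1-carboxylate
Product: 21 methyl (1S,4aS,8aR)-5-[(3E)-5-(TBSO)-3-methylpent-3-en-1-yl]-1,4a,6-trimethyl-1,2,3,4,4a,7,8,8a-octahydronaphthalene-1-carboxylate, via lithium ester enolate 20 (not isolated)
Conditions: LiBH(s-Bu)3 (1.2 equiv), THF, -78 °C; then MeI (5 equiv), HMPA, -78 to 0 °C
Reagents that add atoms: iodomethane, CI
Why: Reductive alkylation of an enoate: conjugate hydride addition at C3 gives the exocyclic ester enolate 20, and C-methylation should occur from the equatorial α face because the axial C10 methyl shields the β face, setting C4 as S with the ester axial and cis to the C10 methyl.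

Step 12
Reactants: 21 methyl (1S,4aS,8aR)-5-[(3E)-5-(TBSO)-3-methylpent-3-en-1-yl]-1,4a,6-trimethyl-1,2,3,4,4a,7,8,8a-octahydronaphthalene-1-carboxylate
Product: 22 methyl (1S,4aS,8aR)-5-[(3E)-5-hydroxy-3-methylpent-3-en-1-yl]-1,4a,6-trimethyl-1,2,3,4,4a,7,8,8a-octahydronaphthalene-1-carboxylate
Conditions: Bu4NF (1.5 equiv), THF, 0 to 23 °C
Reagents that add atoms: none
Why: Fluoride-driven Si–O cleavage frees the allylic alcohol and should leave the hindered tertiary methyl ester untouched.

Step 13
Reactants: 22 methyl (1S,4aS,8aR)-5-[(3E)-5-hydroxy-3-methylpent-3-en-1-yl]-1,4a,6-trimethyl-1,2,3,4,4a,7,8,8a-octahydronaphthalene-1-carboxylate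
Product: 23 methyl (1S,4aS,8aR)-5-[(3E)-5-acetoxy-3-methylpent-3-en-1-yl]-1,4a,6-trimethyl-1,2,3,4,4a,7,8,8a-octahydronaphthalene-1-carboxylate (CNP0206695.1)
Conditions: Ac2O (2 equiv), pyridine, DMAP (cat.), CH2Cl2, 0 to 23 °C
Reagents that add atoms: acetic anhydride, CC(=O)OC(C)=O
Why: DMAP-catalysed acylation of the primary allylic alcohol gives the acetate under non-ionising conditions that keep the E alkene geometry.

**Compound list**

1 | geranyl acetate | CC(C)=CCC/C(C)=C/COC(C)=O | starting material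
2 | (2E)-5-(3,3-dimethyloxiran-2-yl)-3-methylpent-2-en-1-yl acetate (racemic) | CC1(C)OC1CC/C(C)=C/COC(C)=O | intermediate
3 | (2E)-6,7-dihydroxy-3,7-dimethyloct-2-en-1-yl acetate (racemic, not isolated) | CC(C)(O)C(O)CC/C(C)=C/COC(C)=O | intermediate
4 | (2E)-3-methyl-6-oxohex-2-en-1-yl acetate | O=CCC/C(C)=C/COC(C)=O | intermediate
5 | (2E)-3-methylhept-2-en-6-yn-1-yl acetate (not isolated) | C#CCC/C(C)=C/COC(C)=O | intermediate
6 | (2E)-3-methylhept-2-en-6-yn-1-ol | C#CCC/C(C)=C/CO | intermediate
7 | tert-butyl(dimethyl){[(2E)-3-methylhept-2-en-6-yn-1-yl]oxy}silane | C#CCC/C(C)=C/CO[Si](C)(C)C(C)(C)C | intermediate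
8 | 3-methylcyclohex-2-en-1-one | CC1=CC(=O)CCC1 | starting material
9 | diisobutyl[(5E)-7-(TBSO)-5-methylhepta-1,5-dien-2-yl]aluminium (not isolated) | C=C(CC/C(C)=C/CO[Si](C)(C)C(C)(C)C)[Al](CC(C)C)CC(C)C | intermediate
10 | diisobutylaluminium (3S)-3-methyl-3-[(5E)-7-(TBSO)-5-methylhepta-1,5-dien-2-yl]cyclohex-1-en-1-olate (not isolated) | CC(C)C[Al](CC(C)C)OC1=C[C@@](C)(C(=C)CC/C(C)=C/CO[Si](C)(C)C(C)(C)C)CCC1 | intermediate
11 | trimethyl({(3S)-3-methyl-3-[(5E)-7-(TBSO)-5-methylhepta-1,5-dien-2-yl]cyclohex-1-en-1-yl}oxy)silane | C[Si](C)(C)OC1=C[C@@](C)(C(=C)CC/C(C)=C/CO[Si](C)(C)C(C)(C)C)CCC1 | intermediate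
12 | 4-bromo-2-methylbut-1-ene | C=C(C)CCBr | starting material
13 | 4-iodo-2-methylbut-1-ene | C=C(C)CCI | intermediate
14 | lithium (3S)-3-methyl-3-[(5E)-7-(TBSO)-5-methylhepta-1,5-dien-2-yl]cyclohex-1-en-1-olate (not isolated) | [Li]OC1=C[C@@](C)(C(=C)CC/C(C)=C/CO[Si](C)(C)C(C)(C)C)CCC1 | intermediate
15 | (2R,3S)-3-methyl-2-(3-methylbut-3-en-1-yl)-3-[(5E)-7-(TBSO)-5-methylhepta-1,5-dien-2-yl]cyclohexan-1-one (metathesis precursor) | O=C1CCC[C@](C)(C(=C)CC/C(C)=C/CO[Si](C)(C)C(C)(C)C)[C@H]1CCC(C)=C | intermediate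
16 | (4aS,8aR)-5-[(3E)-5-(TBSO)-3-methylpent-3-en-1-yl]-4a,6-dimethyl-3,4,4a,7,8,8a-hexahydronaphthalen-1(2H)-one (trans-fused metathesis product) | O=C1CCC[C@]2(C)C(CC/C(C)=C/CO[Si](C)(C)C(C)(C)C)=C(C)CC[C@@H]12 | intermediate
17 | lithium (4aS,8aR)-5-[(3E)-5-(TBSO)-3-methylpent-3-en-1-yl]-4a,6-dimethyl-3,4,4a,7,8,8a-hexahydronaphthalen-1-olate (not isolated) | [Li]OC1=CCC[C@]2(C)C(CC/C(C)=C/CO[Si](C)(C)C(C)(C)C)=C(C)CC[C@@H]12 | intermediate
18 | (4aS,8aR)-5-[(3E)-5-(TBSO)-3-methylpent-3-en-1-yl]-4a,6-dimethyl-3,4,4a,7,8,8a-hexahydronaphthalen-1-yl trifluoromethanesulfonate | O=S(=O)(OC1=CCC[C@]2(C)C(CC/C(C)=C/CO[Si](C)(C)C(C)(C)C)=C(C)CC[C@@H]12)C(F)(F)F | intermediate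
19 | methyl (4aS,8aR)-5-[(3E)-5-(TBSO)-3-methylpent-3-en-1-yl]-4a,6-dimethyl-3,4,4a,7,8,8a-hexahydronaphthalene-1-carboxylate | COC(=O)C1=CCC[C@]2(C)C(CC/C(C)=C/CO[Si](C)(C)C(C)(C)C)=C(C)CC[C@@H]12 | intermediate
20 | lithium ester enolate of the C3-reduced form of 19, exocyclic C4=C(OMe)OLi, enolate geometry not defined (not isolated) | COC(O[Li])=C1CCC[C@]2(C)C(CC/C(C)=C/CO[Si](C)(C)C(C)(C)C)=C(C)CC[C@@H]12 | intermediate
21 | methyl (1S,4aS,8aR)-5-[(3E)-5-(TBSO)-3-methylpent-3-en-1-yl]-1,4a,6-trimethyl-1,2,3,4,4a,7,8,8a-octahydronaphthalene-1-carboxylate | COC(=O)[C@@]1(C)CCC[C@]2(C)C(CC/C(C)=C/CO[Si](C)(C)C(C)(C)C)=C(C)CC[C@@H]12 | intermediate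
22 | methyl (1S,4aS,8aR)-5-[(3E)-5-hydroxy-3-methylpent-3-en-1-yl]-1,4a,6-trimethyl-1,2,3,4,4a,7,8,8a-octahydronaphthalene-1-carboxylate | COC(=O)[C@@]1(C)CCC[C@]2(C)C(CC/C(C)=C/CO)=C(C)CC[C@@H]12 | intermediate
23 | methyl (1S,4aS,8aR)-5-[(3E)-5-acetoxy-3-methylpent-3-en-1-yl]-1,4a,6-trimethyl-1,2,3,4,4a,7,8,8a-octahydronaphthalene-1-carboxylate | COC(=O)[C@@]1(C)CCC[C@]2(C)C(CC/C(C)=C/COC(C)=O)=C(C)CC[C@@H]12 | target

**Step count.** 13 steps in total. The longest linear sequence is 12 steps (steps 1–5 and 7–13, from geranyl acetate); step 6 is a one-step side branch.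

**Steps most likely to fail** (riskiest first)

Step 8. What may go wrong: the ruthenium carbene may fail to load on, or to add across, the two hindered 1,1-disubstituted alkenes, so that the diene is returned or slowly lost to alkene migration and intermolecular coupling. The fallback sets out from 11 and comes back at 16. It is a relay ring-closing metathesis on a redesigned substrate. Mukaiyama–Michael addition of 11 to but-3-en-2-one (BF3·OEt2, CH2Cl2, -78 °C), again anti to the alkenyl group on C10, should give the diketone (2R,3S)-3-methyl-3-[(5E)-7-(TBSO)-5-methylhepta-1,5-dien-2-yl]-2-(3-oxobutyl)cyclohexan-1-one F1. Its methyl ketone is olefinated with the ylide generated by KN(SiMe3)2 from hex-5-en-1-yltriphenylphosphonium bromide F2 (from 6-bromohex-1-ene and PPh3, MeCN, reflux). The ring ketone, flanked by C5 and the quaternary C10, should be spared. This should give the relay triene (2R,3S)-3-methyl-3-[(5E)-7-(TBSO)-5-methylhepta-1,5-dien-2-yl]-2-(3-methylnona-3,8-dien-1-yl)cyclohexan-1-one F3, as an E/Z mixture at the new alkene, either isomer being usable. With the catalyst of step 8 the terminal vinyl group is taken up first, cyclopentene is expelled, and the metal is handed to C8 as the fully substituted alkylidene. That alkylidene then only has to close onto the C9 methylidene to give 16.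

Step 7. What may go wrong: poor facial selectivity, with the chain entering C5 on both faces of enolate 14 because the methyl and alkenyl groups on C10 differ too little in bulk. The fallback sets out from 11 and comes back at 16. It gives up kinetic control in the alkylation and fixes C5 after ring closure by a stereoconvergent enolate protonation. The alkylation is run as in step 7 and the product is carried on as the mixture of 15 with its C5 epimer (2S,3S)-3-methyl-2-(3-methylbut-3-en-1-yl)-3-[(5E)-7-(TBSO)-5-methylhepta-1,5-dien-2-yl]cyclohexan-1-one F4. Under the conditions of step 8, F4 should close in the same way, giving the cis-fused ketone (4aS,8aS)-5-[(3E)-5-(TBSO)-3-methylpent-3-en-1-yl]-4a,6-dimethyl-3,4,4a,7,8,8a-hexahydronaphthalen-1(2H)-one F5 beside 16. Me3SiCl, NaI and Et3N in MeCN should convert both ketones into the more substituted C4=C5 enol ether trimethyl{[(4aR)-5-[(3E)-5-(TBSO)-3-methylpent-3-en-1-yl]-4a,6-dimethyl-2,3,4,4a,7,8-hexahydronaphthalen-1-yl]oxy}silane F6. MeLi in THF releases lithium (4aR)-5-[(3E)-5-(TBSO)-3-methylpent-3-en-1-yl]-4a,6-dimethyl-2,3,4,4a,7,8-hexahydronaphthalen-1-olate F7. Quenching at -78 °C with 2,6-di-tert-butyl-4-methylphenol should deliver the proton to C5 from the α face, anti to the angular C10 methyl, to give 16.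

Step 11. What may go wrong: hydride transfer to the hindered trisubstituted enoate may stall, or attack at the ester carbonyl may compete, so that the enolate needed for methylation is not formed cleanly. The fallback sets out from 19 and comes back at 21. It separates the reduction from the methylation. Mg turnings in MeOH (0 to 23 °C) should reduce the conjugated C3=C4 bond by electron transfer and leave the isolated alkenes and the silyl ether alone. This gives methyl (4aS,8aS)-5-[(3E)-5-(TBSO)-3-methylpent-3-en-1-yl]-4a,6-dimethyl-1,2,3,4,4a,7,8,8a-octahydronaphthalene-1-carboxylate F8 (trans-fused, H5 still α, the 8a descriptor changing by priority only; mixture of C4 epimers). LiN(iPr)2 (THF, -78 °C) then forms the same ester enolate 20, and MeI methylates it from the α face as in step 11 to give 21.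

**Further compounds**

F1 | step 8 | (2R,3S)-3-methyl-3-[(5E)-7-(TBSO)-5-methylhepta-1,5-dien-2-yl]-2-(3-oxobutyl)cyclohexan-1-one | O=C1CCC[C@](C)(C(=C)CC/C(C)=C/CO[Si](C)(C)C(C)(C)C)[C@H]1CCC(C)=O
F2 | step 8 | hex-5-en-1-yltriphenylphosphonium bromide | C=CCCCC[P+](c1ccccc1)(c1ccccc1)c1ccccc1.[Br-]
F3 | step 8 | (2R,3S)-3-methyl-3-[(5E)-7-(TBSO)-5-methylhepta-1,5-dien-2-yl]-2-(3-methylnona-3,8-dien-1-yl)cyclohexan-1-one (E/Z mixture at the new alkene) | O=C1CCC[C@](C)(C(=C)CC/C(C)=C/CO[Si](C)(C)C(C)(C)C)[C@H]1CCC(C)=CCCCC=C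
F4 | step 7 | (2S,3S)-3-methyl-2-(3-methylbut-3-en-1-yl)-3-[(5E)-7-(TBSO)-5-methylhepta-1,5-dien-2-yl]cyclohexan-1-one (C5 epimer of 15) | O=C1CCC[C@](C)(C(=C)CC/C(C)=C/CO[Si](C)(C)C(C)(C)C)[C@@H]1CCC(C)=C
F5 | step 7 | (4aS,8aS)-5-[(3E)-5-(TBSO)-3-methylpent-3-en-1-yl]-4a,6-dimethyl-3,4,4a,7,8,8a-hexahydronaphthalen-1(2H)-one (cis-fused C5 epimer of 16) | O=C1CCC[C@]2(C)C(CC/C(C)=C/CO[Si](C)(C)C(C)(C)C)=C(C)CC[C@H]12
F6 | step 7 | trimethyl{[(4aR)-5-[(3E)-5-(TBSO)-3-methylpent-3-en-1-yl]-4a,6-dimethyl-2,3,4,4a,7,8-hexahydronaphthalen-1-yl]oxy}silane | C[Si](C)(C)OC1=C2CCC(C)=C(CC/C(C)=C/CO[Si](C)(C)C(C)(C)C)[C@@]2(C)CCC1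
F7 | step 7 | lithium (4aR)-5-[(3E)-5-(TBSO)-3-methylpent-3-en-1-yl]-4a,6-dimethyl-2,3,4,4a,7,8-hexahydronaphthalen-1-olate | [Li]OC1=C2CCC(C)=C(CC/C(C)=C/CO[Si](C)(C)C(C)(C)C)[C@@]2(C)CCC1
F8 | step 11 | methyl (4aS,8aS)-5-[(3E)-5-(TBSO)-3-methylpent-3-en-1-yl]-4a,6-dimethyl-1,2,3,4,4a,7,8,8a-octahydronaphthalene-1-carboxylate (trans-fused, mixture of C4 epimers) | COC(=O)C1CCC[C@]2(C)C(CC/C(C)=C/CO[Si](C)(C)C(C)(C)C)=C(C)CC[C@@H]12
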